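**Strategy.** The route rests on one disconnection: ring B is cut at C9–C10 and the side chain at C11–C12 (halimane numbering). A single palladium-catalysed step turns an achiral 2-iodoenone into the bicyclic core: 6-exo carbopalladation of an isopropenyl group from C10 closes ring B and creates the quaternary stereocentre C9 under ligand control, and the alkylpalladium is captured by CO and methanol. The step exploits that C9 carries the sp2 carbon C10, the methyl C20 and the CH2 group C11, so palladium on C11 has no β-hydrogen. The precursor is 2-iodo-4,4-dimethylcyclohex-2-enone (C1–C5, C10 of ring A) bearing at C5 the chain C6–C7–C8(dioxolane)–C9(=C11H2)–C20.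

Key step: step 6

Remark: halimane numbering is used for all bicyclic compounds (ring A C1–C5, C10; ring B C5–C10; α is the face of the C11 chain on C9); C9 is S in 15–22 and R from 23 on only because the CIP rank of C8 changes, the arrangement in space being the same.

Assumption: the sense of induction of the chiral ligands in steps 6 and 16 cannot be predicted safely; each is used as the hand that a first run (step 6) or a model Grignard reagent (step 16) shows to deliver the drawn configuration.

Step 1
Reactants: 1 2-bromopropene; 2 3-bromopropanoyl chloride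
Product: 5 5-bromo-2-methylpent-1-en-3-one, via isopropenylmagnesium bromide 3 (not isolated), via isopropenylzinc chloride 4 (not isolated)
Conditions: Mg, THF, 40 °C; ZnCl2, 0 °C; then 2, Pd(PPh3)4 (2 mol%), THF, 0 °C to rt
Reagents that add atoms: none
Why: Negishi acylation, in which the alkenylzinc reagent couples with the acid chloride under zerovalent palladium and should touch neither the primary bromide nor the vinyl ketone that forms.

Step 2
Reactants: 5 5-bromo-2-methylpent-1-en-3-one
Product: 6 2-(2-bromoethyl)-2-(prop-1-en-2-yl)-1,3-dioxolane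
Conditions: TMSOCH2CH2OTMS (1.5 equiv), TMSOTf (5 mol%), CH2Cl2, −78 to −20 °C; pyridine quench
Reagents that add atoms: 1,2-bis(trimethylsilyloxy)ethane C[Si](C)(C)OCCO[Si](C)(C)C
Why: Aprotic ketalisation by silyl transfer through an oxocarbenium ion should convert the vinyl ketone at low temperature without conjugate addition, alkene migration or loss of HBr.

Step 3
Reactants: 7 4,4-dimethylcyclohexane-1,3-dione
Product: 8 3-isobutoxy-6,6-dimethylcyclohex-2-en-1-one
Conditions: i-BuOH, TsOH·H2O (cat.), toluene, reflux, Dean–Stark trap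
Reagents that add atoms: 2-methylpropan-1-ol CC(C)CO
Why: Acid-catalysed enol etherification with azeotropic removal of water should take place at the carbonyl remote from the quaternary carbon, so the carbonyl next to CMe2 stays as the ketone of the vinylogous ester.

Step 4
Reactants: 6 2-(2-bromoethyl)-2-(prop-1-en-2-yl)-1,3-dioxolane; 8 3-isobutoxy-6,6-dimethylcyclohex-2-en-1-one
Product: 11 4,4-dimethyl-3-{2-[2-(prop-1-en-2-yl)-1,3-dioxolan-2-yl]ethyl}cyclohex-2-en-1-one, via Grignard reagent 9 (not isolated), via tertiary carbinol adduct 10 (not isolated)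
Conditions: 6, Mg, THF, 20 °C; add to 8, LaCl3·2LiCl (0.3 equiv), THF, 0 °C; then 5% aq. oxalic acid, 0 °C, 30 min
Reagents that add atoms: water O
Why: Stork–Danheiser alkylative carbonyl transposition, in which 1,2-addition to the vinylogous ester (no α′ hydrogen, so no enolisation) is followed by enol ether hydrolysis and loss of water, both far faster than hydrolysis of the dioxolane.

Step 5
Reactants: 11 4,4-dimethyl-3-{2-[2-(prop-1-en-2-yl)-1,3-dioxolan-2-yl]ethyl}cyclohex-2-en-1-one
Product: 12 2-iodo-4,4-dimethyl-3-{2-[2-(prop-1-en-2-yl)-1,3-dioxolan-2-yl]ethyl}cyclohex-2-en-1-one (achiral)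
Conditions: I2 (2 equiv), pyridine, DMAP (0.2 equiv), CH2Cl2, rt to 40 °C, dark
Reagents that add atoms: iodine II
Why: Amine-mediated α-iodination of a cyclic enone (conjugate addition of the pyridine base, iodination of the enolate, elimination), under which the isolated isopropenyl group and the ketal should stay intact.

Step 6
Reactants: 12 2-iodo-4,4-dimethyl-3-{2-[2-(prop-1-en-2-yl)-1,3-dioxolan-2-yl]ethyl}cyclohex-2-en-1-one; 13 carbon monoxide; 14 methanol
Product: 15 methyl (9S)-8,8-ethylenedioxy-1-oxo-13,14,15,16,17-pentanorhalim-5(10)-en-12-oate (enone C1=O/C5=C10, CH2CO2Me and CH3 on C9)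
Conditions: Pd(OAc)2 (10 mol%), BINAP (20 mol%, the enantiomer that gives the 9S keto ester), Ag3PO4 (1.0 equiv), CO (1 atm, balloon), MeOH (10 equiv), DMA, 70 °C
Reagents that add atoms: none
Why: Proposed new method: zerovalent palladium formed from Pd(OAc)2 and BINAP inserts into the C10–I bond of 12, Ag3PO4 removes iodide so that the cationic alkenylpalladium keeps both phosphorus atoms and binds the isopropenyl group, and syn migratory insertion forms C9–C10. Ring B closes in the 6-exo-trig mode, which the three-atom tether C6–C7–C8 (helped by the gem-dialkoxy carbon C8) imposes over 7-endo attack. The alkylpalladium on neopentyl C11 has no β-hydrogen, so it lives long enough to insert CO, and methanol cleaves the acylpalladium to the ester, forming C11–C12 and returning zerovalent palladium. The closest known reactions are enantioselective domino Heck–alkoxycarbonylations of aryl halides and triflates that form quaternary carbons through neopentyl palladium alkyls, and intramolecular Heck reactions of 2-iodoenones; the six-ring, iodoenone case with asymmetric induction is the extrapolation. C9 is the only new stereocentre and is set by which face of the 1,1-disubstituted alkene is bound in the chiral pocket of the bisphosphine, the substrate itself being achiral. The step needs ring closure to outrun direct methoxycarbonylation of the alkenylpalladium, which the intramolecular alkene and the low CO pressure secure, and it needs exo regiochemistry, which the tether length secures.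

Step 7
Reactants: 15 methyl (9S)-8,8-ethylenedioxy-1-oxo-13,14,15,16,17-pentanorhalim-5(10)-en-12-oate
Product: 16 (9S)-8,8-ethylenedioxy-13,14,15,16,17-pentanorhalim-5(10)-ene-1,12-diol (both C1 epimers)
Conditions: LiAlH4, THF, 0 °C
Reagents that add atoms: none
Why: Hydride reduction of the ester to the primary alcohol with 1,2-reduction of the enone, the uncontrolled C1 carbinol centre being erased in the next step.

Step 8
Reactants: 16 (9S)-8,8-ethylenedioxy-13,14,15,16,17-pentanorhalim-5(10)-ene-1,12-diol
Product: 17 (9S)-8,8-ethylenedioxy-12-hydroxy-13,14,15,16,17-pentanorhalim-5(10)-en-1-one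
Conditions: MnO2 (20 equiv), CH2Cl2, rt
Reagents that add atoms: none
Why: Chemoselective MnO2 oxidation of the allylic alcohol should restore the C1 enone and leave the saturated primary alcohol at C12 free.

Step 9
Reactants: 17 (9S)-8,8-ethylenedioxy-12-hydroxy-13,14,15,16,17-pentanorhalim-5(10)-en-1-one
Product: 20 (5S,9S)-12-(tert-butyldiphenylsilyloxy)-8,8-ethylenedioxy-13,14,15,16,17-pentanorhalim-1(10)-en-1-yl trifluoromethanesulfonate (H5 α), via dilithium alkoxide enolate 18 (not isolated), via silylated lithium enolate 19 (not isolated)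
Conditions: Li (2.5 equiv), NH3–THF, −78 °C; isoprene; NH3 off; TBDPSCl (1.2 equiv), THF, 0 °C to rt; PhNTf2 (1.3 equiv), 0 °C to rt
Reagents that add atoms: tert-butyl(chloro)diphenylsilane CC(C)(C)[Si](Cl)(c1ccccc1)c1ccccc1; N-phenylbis(trifluoromethanesulfonimide) O=S(=O)(N(c1ccccc1)S(=O)(=O)C(F)(F)F)C(F)(F)F
Why: Dissolving-metal (Birch-type) reduction of the enone gives a C5 carbanion and a regiodefined C1 enolate; the C12 hydroxyl on the α-face arm of C9 should pass its proton to C5 through a seven-membered array (internal protonation by a nearby hydroxyl is known for enone reductions in ammonia), so H5 enters cis to C11 with C4 equatorial on ring B; the primary alkoxide is then silylated by the bulky chlorosilane, which is inert to the lithium enolate in THF, and the enolate is O-triflated.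

Step 10
Reactants: 20 (5S,9S)-12-(tert-butyldiphenylsilyloxy)-8,8-ethylenedioxy-13,14,15,16,17-pentanorhalim-1(10)-en-1-yl trifluoromethanesulfonate
Product: 21 (5S,9S)-12-(tert-butyldiphenylsilyloxy)-8,8-ethylenedioxy-13,14,15,16,17-pentanorhalim-1(10)-ene
Conditions: Pd(OAc)2 (5 mol%), PPh3 (10 mol%), HCO2H (2 equiv), Bu3N (3 equiv), DMF, 60 °C
Reagents that add atoms: none
Why: Palladium-catalysed formate reduction of the enol triflate (oxidative addition, decarboxylation of formate, C–H reductive elimination) should replace OTf by H and leave the alkene fixed at C1=C10.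

Step 11
Reactants: 21 (5S,9S)-12-(tert-butyldiphenylsilyloxy)-8,8-ethylenedioxy-13,14,15,16,17-pentanorhalim-1(10)-ene
Product: 22 (5S,9S)-12-(tert-butyldiphenylsilyloxy)-13,14,15,16,17-pentanorhalim-1(10)-en-8-one
Conditions: 2 M aq. HCl–THF (1:4), 40 °C
Reagents that add atoms: water O
Why: Acid hydrolysis of the dioxolane, now an ordinary ketal on a saturated carbon, should free the C8 ketone while the silyl ether and the trisubstituted alkene withstand dilute aqueous acid.

Step 12
Reactants: 22 (5S,9S)-12-(tert-butyldiphenylsilyloxy)-13,14,15,16,17-pentanorhalim-1(10)-en-8-one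
Product: 23 (5S,9R)-12-(tert-butyldiphenylsilyloxy)-13,14,15,16-tetranorhalima-1(10),8(17)-diene
Conditions: Ph3PCH3Br (5 equiv), KOtBu (4.8 equiv), toluene, 90 °C
Reagents that add atoms: methyltriphenylphosphonium bromide C[P+](c1ccccc1)(c1ccccc1)c1ccccc1.[Br-]
Why: Wittig methylenation with excess ylide at raised temperature should convert the hindered ketone next to quaternary C9, the only enolisable position (C7) bearing no stereocentre and no other electrophile being present.

Step 13
Reactants: 23 (5S,9R)-12-(tert-butyldiphenylsilyloxy)-13,14,15,16-tetranorhalima-1(10),8(17)-diene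
Product: 24 (5S,8R,9R)-12-(tert-butyldiphenylsilyloxy)-13,14,15,16-tetranorhalim-1(10)-ene (C17 α, H8 β)
Conditions: H2 (4 atm), RhCl(PPh3)3 (10 mol%), toluene, rt
Reagents that add atoms: none
Why: Homogeneous hydrogenation with RhCl(PPh3)3 should reduce the 1,1-disubstituted alkene and spare the hindered trisubstituted C1=C10 alkene; with H5 axial and C4 equatorial on ring B the C11 arm on C9 is axial on the α face, so hydrogen should add to C8 from the β face and place C17 equatorial and α.

Step 14
Reactants: 24 (5S,8R,9R)-12-(tert-butyldiphenylsilyloxy)-13,14,15,16-tetranorhalim-1(10)-ene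
Product: 25 (5S,8R,9R)-13,14,15,16-tetranorhalim-1(10)-en-12-ol
Conditions: TBAF, THF, rt
Reagents that add atoms: none
Why: Fluoride-induced cleavage of the silyl ether, driven by the Si–F bond, should free the primary alcohol without touching the alkene.

Step 15
Reactants: 25 (5S,8R,9R)-13,14,15,16-tetranorhalim-1(10)-en-12-ol
Product: 26 (5S,8R,9R)-12-bromo-13,14,15,16-tetranorhalim-1(10)-ene
Conditions: CBr4, PPh3, CH2Cl2, 0 °C
Reagents that add atoms: tetrabromomethane BrC(Br)(Br)Br
Why: Appel bromination converts the unhindered primary alcohol through its alkoxyphosphonium salt under neutral conditions.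

Step 16
Reactants: 26 (5S,8R,9R)-12-bromo-13,14,15,16-tetranorhalim-1(10)-ene; 27 methyl (E)-but-2-enoate (methyl crotonate)
Product: 29 methyl (5S,8R,9R,13R)-halim-1(10)-en-15-oate, via Grignard reagent 28 (not isolated)
Conditions: Mg, Et2O, reflux; then slow addition to 27 (1.3 equiv), CuI (3 mol%), Tol-BINAP (4.5 mol%, the antipode that furnishes the 13R ester), t-BuOMe, −40 °C
Reagents that add atoms: none
Why: Copper-catalysed asymmetric conjugate addition of a Grignard reagent to an α,β-unsaturated ester forms C12–C13, the chiral bisphosphine–copper complex choosing the enantioface of the crotonate and so setting C13 (R) independently of the distant ring stereocentres.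

Step 17
Reactants: 29 methyl (5S,8R,9R,13R)-halim-1(10)-en-15-oate
Product: 30 (5S,8R,9R,13R)-halim-1(10)-en-15-oic acid
Conditions: LiOH, THF–MeOH–H2O, 40 °C; then 1 M HCl
Reagents that add atoms: lithium hydroxide [Li+].[OH-]
Why: Saponification of an unhindered methyl ester; C13 is β to the carboxyl group and cannot epimerise.

Step 18
Reactants: 30 (5S,8R,9R,13R)-halim-1(10)-en-15-oic acid; 31 (R)-solketal [(4R)-2,2-dimethyl-1,3-dioxolan-4-yl]methanol
Product: 32 [(4S)-2,2-dimethyl-1,3-dioxolan-4-yl]methyl (5S,8R,9R,13R)-halim-1(10)-en-15-oate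
Conditions: EDC·HCl, DMAP (cat.), CH2Cl2, rt
Reagents that add atoms: none
Why: Steglich esterification acylates the only free hydroxyl of solketal, whose stereocentre is untouched (the descriptor changes from R to S by priority only).

Step 19
Reactants: 32 [(4S)-2,2-dimethyl-1,3-dioxolan-4-yl]methyl (5S,8R,9R,13R)-halim-1(10)-en-15-oate
Product: 33 (2S)-2,3-dihydroxypropyl (5S,8R,9R,13R)-halim-1(10)-en-15-oate
Conditions: AcOH–H2O (4:1), 40 °C
Reagents that add atoms: none
Why: Mild acid hydrolysis of the acetonide should free the diol under conditions too weak to move the acyl group or to protonate the trisubstituted alkene.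

Step 20
Reactants: 33 (2S)-2,3-dihydroxypropyl (5S,8R,9R,13R)-halim-1(10)-en-15-oate
Product: 34 (2S)-3-acetoxy-2-hydroxypropyl (5S,8R,9R,13R)-halim-1(10)-en-15-oate (CNP0317518.1)
Conditions: AcCl (1.05 equiv), 2,4,6-collidine, CH2Cl2, −78 °C
Reagents that add atoms: acetyl chloride CC(=O)Cl
Why: Selective acylation of the primary hydroxyl with acetyl chloride and a hindered pyridine base at low temperature, where the secondary hydroxyl reacts far more slowly and acyl migration is suppressed.

**Compound list**
1 | 2-bromopropene | CC(Br)=C | starting material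
2 | 3-bromopropanoyl chloride | O=C(Cl)CCBr | starting material
3 | isopropenylmagnesium bromide | CC(=C)[Mg]Br | intermediate (not isolated)
4 | isopropenylzinc chloride | CC(=C)[Zn]Cl | intermediate (not isolated)
5 | 5-bromo-2-methylpent-1-en-3-one | CC(=C)C(=O)CCBr | intermediate
6 | 2-(2-bromoethyl)-2-(prop-1-en-2-yl)-1,3-dioxolane | CC(=C)C1(CCBr)OCCO1 | intermediate
7 | 4,4-dimethylcyclohexane-1,3-dione | CC1(C)CCC(=O)CC1=O | starting material
8 | 3-isobutoxy-6,6-dimethylcyclohex-2-en-1-one | CC(C)COC1=CC(=O)C(C)(C)CC1 | intermediate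
9 | {2-[2-(prop-1-en-2-yl)-1,3-dioxolan-2-yl]ethyl}magnesium bromide | CC(=C)C1(CC[Mg]Br)OCCO1 | intermediate (not isolated)
10 | bromomagnesium alkoxide of 3-isobutoxy-6,6-dimethyl-1-{2-[2-(prop-1-en-2-yl)-1,3-dioxolan-2-yl]ethyl}cyclohex-2-en-1-ol (racemic) | CC(C)COC1=CC(O[Mg]Br)(CCC2(OCCO2)C(C)=C)C(C)(C)CC1 | intermediate (not isolated)
11 | 4,4-dimethyl-3-{2-[2-(prop-1-en-2-yl)-1,3-dioxolan-2-yl]ethyl}cyclohex-2-en-1-one | O=C1CCC(C)(C)C(CCC2(OCCO2)C(C)=C)=C1 | intermediate
12 | 2-iodo-4,4-dimethyl-3-{2-[2-(prop-1-en-2-yl)-1,3-dioxolan-2-yl]ethyl}cyclohex-2-en-1-one (achiral) | O=C1CCC(C)(C)C(CCC2(OCCO2)C(C)=C)=C1I | intermediate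
13 | carbon monoxide | [C-]#[O+] | starting material
14 | methanol | CO | starting material
15 | methyl (9S)-8,8-ethylenedioxy-1-oxo-13,14,15,16,17-pentanorhalim-5(10)-en-12-oate | COC(=O)C[C@@]1(C)C2=C(CCC13OCCO3)C(C)(C)CCC2=O | intermediate
16 | (9S)-8,8-ethylenedioxy-13,14,15,16,17-pentanorhalim-5(10)-ene-1,12-diol (C1 epimers) | OCC[C@@]1(C)C2=C(CCC13OCCO3)C(C)(C)CCC2O | intermediate
17 | (9S)-8,8-ethylenedioxy-12-hydroxy-13,14,15,16,17-pentanorhalim-5(10)-en-1-one | OCC[C@@]1(C)C2=C(CCC13OCCO3)C(C)(C)CCC2=O | intermediate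
18 | dilithium C12 alkoxide C1 enolate, H5 α (5S,9S) | [Li]OCC[C@@]1(C)C2=C(O[Li])CCC(C)(C)[C@@H]2CCC13OCCO3 | intermediate (not isolated)
19 | lithium C1 enolate of the C12 tert-butyldiphenylsilyl ether (5S,9S) | CC(C)(C)[Si](c1ccccc1)(c1ccccc1)OCC[C@@]1(C)C2=C(O[Li])CCC(C)(C)[C@@H]2CCC13OCCO3 | intermediate (not isolated)
20 | (5S,9S)-12-(tert-butyldiphenylsilyloxy)-8,8-ethylenedioxy-13,14,15,16,17-pentanorhalim-1(10)-en-1-yl trifluoromethanesulfonate | CC(C)(C)[Si](c1ccccc1)(c1ccccc1)OCC[C@@]1(C)C2=C(OS(=O)(=O)C(F)(F)F)CCC(C)(C)[C@@H]2CCC13OCCO3 | intermediate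
21 | (5S,9S)-12-(tert-butyldiphenylsilyloxy)-8,8-ethylenedioxy-13,14,15,16,17-pentanorhalim-1(10)-ene | CC(C)(C)[Si](c1ccccc1)(c1ccccc1)OCC[C@@]1(C)C2=CCCC(C)(C)[C@@H]2CCC13OCCO3 | intermediate
22 | (5S,9S)-12-(tert-butyldiphenylsilyloxy)-13,14,15,16,17-pentanorhalim-1(10)-en-8-one | CC(C)(C)[Si](c1ccccc1)(c1ccccc1)OCC[C@@]1(C)C2=CCCC(C)(C)[C@@H]2CCC1=O | intermediate
23 | (5S,9R)-12-(tert-butyldiphenylsilyloxy)-13,14,15,16-tetranorhalima-1(10),8(17)-diene | CC(C)(C)[Si](c1ccccc1)(c1ccccc1)OCC[C@@]1(C)C2=CCCC(C)(C)[C@@H]2CCC1=C | intermediate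
24 | (5S,8R,9R)-12-(tert-butyldiphenylsilyloxy)-13,14,15,16-tetranorhalim-1(10)-ene | CC(C)(C)[Si](c1ccccc1)(c1ccccc1)OCC[C@@]1(C)C2=CCCC(C)(C)[C@@H]2CC[C@H]1C | intermediate
25 | (5S,8R,9R)-13,14,15,16-tetranorhalim-1(10)-en-12-ol | OCC[C@@]1(C)C2=CCCC(C)(C)[C@@H]2CC[C@H]1C | intermediate
26 | (5S,8R,9R)-12-bromo-13,14,15,16-tetranorhalim-1(10)-ene | BrCC[C@@]1(C)C2=CCCC(C)(C)[C@@H]2CC[C@H]1C | intermediate
27 | methyl (E)-but-2-enoate | C/C=C/C(=O)OC | starting material
28 | (5S,8R,9R)-13,14,15,16-tetranorhalim-1(10)-en-12-ylmagnesium bromide | Br[Mg]CC[C@@]1(C)C2=CCCC(C)(C)[C@@H]2CC[C@H]1C | intermediate (not isolated)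
29 | methyl (5S,8R,9R,13R)-halim-1(10)-en-15-oate | COC(=O)C[C@H](C)CC[C@@]1(C)C2=CCCC(C)(C)[C@@H]2CC[C@H]1C | intermediate
30 | (5S,8R,9R,13R)-halim-1(10)-en-15-oic acid | OC(=O)C[C@H](C)CC[C@@]1(C)C2=CCCC(C)(C)[C@@H]2CC[C@H]1C | intermediate
31 | (R)-solketal | CC1(C)OC[C@@H](CO)O1 | starting material
32 | [(4S)-2,2-dimethyl-1,3-dioxolan-4-yl]methyl (5S,8R,9R,13R)-halim-1(10)-en-15-oate | CC1(C)OC[C@@H](COC(=O)C[C@H](C)CC[C@@]2(C)C3=CCCC(C)(C)[C@@H]3CC[C@H]2C)O1 | intermediate
33 | (2S)-2,3-dihydroxypropyl (5S,8R,9R,13R)-halim-1(10)-en-15-oate | OC[C@H](O)COC(=O)C[C@H](C)CC[C@@]1(C)C2=CCCC(C)(C)[C@@H]2CC[C@H]1C | intermediate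
34 | (2S)-3-acetoxy-2-hydroxypropyl (5S,8R,9R,13R)-halim-1(10)-en-15-oate | CC(=O)OC[C@H](O)COC(=O)C[C@H](C)CC[C@@]1(C)C2=CCCC(C)(C)[C@@H]2CC[C@H]1C | target

Total step count: 20. Longest linear sequence: 19 steps (steps 1, 2 and 4–20).

**Steps most likely to fail**

1. Step 6 (key step). Carbon monoxide may take the place of one phosphorus atom or of the alkene on the cationic palladium, so that enantioface discrimination is weak, or it may insert into the alkenylpalladium before ring closure. Fallback: from 12 the domino is run without a chiral ligand (Pd(OAc)2, PPh3, Et3N, CO, MeOH, DMF, 70 °C; the known racemic Heck–alkoxycarbonylation through a neopentyl palladium alkyl) to give the racemic keto ester F1. LiOH gives the racemic keto acid F2, which is resolved by fractional crystallisation of its salt with 1-phenylethylamine, the salt of the 9S acid F3 (the amine is taken as whichever antipode gives the less soluble salt of the wanted acid). Acidification frees the (9S)-keto acid F4, and LiAlH4 reduces acid and ketone together to the diol 16, where the route is rejoined.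

2. Step 9. C5 may take its proton from ammonia on the ring B conformer that has the C9 methyl axial, which means poor facial selectivity at C5; the alkoxide may also be silylated too slowly before the triflating agent is added. Fallback: from 15, Luche reduction (NaBH4, CeCl3·7H2O, MeOH) gives the C1 allylic alcohols; the 1β-alcohol F5 is separated from the 1α-alcohol F6, which is returned to 15 with MnO2. Mitsunobu displacement of F5 with 2-nitrobenzenesulfonyl hydrazide (PPh3, DEAD, N-methylmorpholine, THF, −30 °C) inverts C1 and gives the 1α-sulfonylhydrazine F7. On warming this loses the sulfinic acid to give the allylic diazene F8, whose retro-ene loss of N2 delivers hydrogen to C5 on the α face and moves the alkene to C1=C10, giving the alkene ester F9 (the known reductive 1,3-transposition of allylic alcohols, in which the C1 configuration fixes C5). LiAlH4 gives the alkene alcohol F10, and TBDPSCl with imidazole gives 21, where the route is rejoined.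

3. Step 5. Conjugate addition of the amine to C5, which is fully substituted and flanked by the gem-dimethyl carbon, may be too slow, so that iodination stalls or iodine begins to attack the isopropenyl group on long heating. Fallback: from 8, whose C2 is the nucleophilic carbon of an enol ether, iodination (I2, pyridine, CH2Cl2, rt) gives the 2-iodo vinylogous ester F11. Addition of the Grignard reagent 9 in the presence of CeCl3 (THF, −78 °C, to suppress iodine–magnesium exchange) gives the tertiary carbinol F12, and dilute aqueous oxalic acid effects the same Stork–Danheiser transposition to give 12, where the route is rejoined.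

**Further compounds**
F1 | step 6 | racemic methyl 8,8-ethylenedioxy-1-oxo-13,14,15,16,17-pentanorhalim-5(10)-en-12-oate | COC(=O)CC1(C)C2=C(CCC13OCCO3)C(C)(C)CCC2=O
F2 | step 6 | racemic 8,8-ethylenedioxy-1-oxo-13,14,15,16,17-pentanorhalim-5(10)-en-12-oic acid | OC(=O)CC1(C)C2=C(CCC13OCCO3)C(C)(C)CCC2=O
F3 | step 6 | 1-phenylethylammonium salt of the (9S)-keto acid (one amine enantiomer, its stereochemistry not shown) | [O-]C(=O)C[C@@]1(C)C2=C(CCC13OCCO3)C(C)(C)CCC2=O.CC([NH3+])c1ccccc1
F4 | step 6 | (9S)-8,8-ethylenedioxy-1-oxo-13,14,15,16,17-pentanorhalim-5(10)-en-12-oic acid | OC(=O)C[C@@]1(C)C2=C(CCC13OCCO3)C(C)(C)CCC2=O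
F5 | step 9 | methyl (1R,9S)-8,8-ethylenedioxy-1β-hydroxy-13,14,15,16,17-pentanorhalim-5(10)-en-12-oate | COC(=O)C[C@@]1(C)C2=C(CCC13OCCO3)C(C)(C)CC[C@H]2O
F6 | step 9 | methyl (1S,9S)-8,8-ethylenedioxy-1α-hydroxy-13,14,15,16,17-pentanorhalim-5(10)-en-12-oate | COC(=O)C[C@@]1(C)C2=C(CCC13OCCO3)C(C)(C)CC[C@@H]2O
F7 | step 9 | methyl (9S)-8,8-ethylenedioxy-1α-[1-(2-nitrophenylsulfonyl)hydrazinyl]-13,14,15,16,17-pentanorhalim-5(10)-en-12-oate | COC(=O)C[C@@]1(C)C2=C(CCC13OCCO3)C(C)(C)CC[C@@H]2N(N)S(=O)(=O)c1ccccc1[N+](=O)[O-]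
F8 | step 9 | methyl (9S)-1α-diazenyl-8,8-ethylenedioxy-13,14,15,16,17-pentanorhalim-5(10)-en-12-oate | COC(=O)C[C@@]1(C)C2=C(CCC13OCCO3)C(C)(C)CC[C@@H]2N=N
F9 | step 9 | methyl (5S,9S)-8,8-ethylenedioxy-13,14,15,16,17-pentanorhalim-1(10)-en-12-oate | COC(=O)C[C@@]1(C)C2=CCCC(C)(C)[C@@H]2CCC13OCCO3
F10 | step 9 | (5S,9S)-8,8-ethylenedioxy-13,14,15,16,17-pentanorhalim-1(10)-en-12-ol | OCC[C@@]1(C)C2=CCCC(C)(C)[C@@H]2CCC13OCCO3
F11 | step 5 | 2-iodo-3-isobutoxy-6,6-dimethylcyclohex-2-en-1-one | CC(C)COC1=C(I)C(=O)C(C)(C)CC1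
F12 | step 5 | 2-iodo-3-isobutoxy-6,6-dimethyl-1-{2-[2-(prop-1-en-2-yl)-1,3-dioxolan-2-yl]ethyl}cyclohex-2-en-1-ol (racemic) | CC(C)COC1=C(I)C(O)(CCC2(OCCO2)C(C)=C)C(C)(C)CC1
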